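## Retrosynthetic overview
1. The benzene ring, the benzylic carbon and both phenolic oxygens are bought together in 4-methylcatechol 1. No ring is formed in the route.
2. The three C–Br bonds come from exhaustive electrophilic bromination of 1 to give 2. The ring still carries CH3 rather than CHO, so it is electron-rich, and every free position is filled, so there is no regiochemical question.
3. The key disconnection is aldehyde C=O back to Ar–CH3. The methyl of 2 is oxygenated with water as the O source, through o-quinone 3, quinone methide 4, benzyl alcohol 5 and o-quinone 6, to target 7.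
4. Order: C–Br bonds first, the C–O bond last.

Assumption: the target is an achiral, planar arene with no stereocentre. No enantiomer has to be selected, and the given SMILES defines the structure fully.

## Route

Step 1
Reactants: 1 4-methylbenzene-1,2-diol (4-methylcatechol)
Product: 2 3,4,6-tribromo-5-methylbenzene-1,2-diol
Conditions: Br2 (3.1 equiv), AcOH, 10 °C → rt, 3 h; pour into H2O, filter
Reagents that add atoms: bromine, BrBr
Why: Exhaustive electrophilic aromatic bromination, in which two OH groups and the CH3 activate all three free ring positions (as in the bromination of catechol to tetrabromocatechol), the HBr that builds up keeps the catechol from being oxidised to the quinone, and no stereocentre is formed.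

Step 2
Reactants: 2 3,4,6-tribromo-5-methylbenzene-1,2-diol
Product: 7 2,3,6-tribromo-4,5-dihydroxybenzaldehyde, via o-quinone 3 (not isolated), via quinone methide 4 (not isolated), via benzyl alcohol 5 (not isolated), via hydroxymethyl-o-quinone 6 (not isolated)
Conditions: DDQ (2.05 equiv), NaOAc (20 mol %), AcOH/H2O 9:1 (0.05 M), Ar, rt → 60 °C, 6–12 h; filter off the hydroquinone, crystallise
Reagents that add atoms: water, O
Why: Proposed new method: a quinone-relay benzylic C–H oxygenation of a free, ring-blocked 4-methylcatechol, in which DDQ (roughly 1.0 V) dehydrogenates catechol 2 (roughly 0.8 V) to o-quinone 3, the AcOH/AcO− buffer shuttles a methyl proton (acidified by the vinylogous 1,2-dione and three Br) to O-1 to give the 2-hydroxy-p-quinone methide 4 (direct hydride abstraction from the CH3 of 2 by DDQ or by 3 leads to the same species), water adds 1,6 to the exocyclic carbon so that rearomatisation drives the first C–O bond formation (5), and a second dehydrogenation gives 6, whose prototropic tautomer is the aldehyde 7 itself; the three bromines block the ring Michael additions and dimerisations that normally consume 4-methyl-o-quinones, and 7, the most electron-poor catechol in the flask, is not oxidised further by the 2.05 equiv of DDQ; the closest known reaction types are the DDQ/aqueous oxidation of 2,6-disubstituted p-cresols to 4-hydroxybenzaldehydes through p-quinone methides and the o-quinone → quinone methide tautomerisation of 4-alkylcatechols, neither shown preparatively on a free perhalogenated methylcatechol; no stereocentre is formed.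

## Compound list
1 | 4-methylbenzene-1,2-diol (4-methylcatechol) | Cc1ccc(O)c(O)c1 | starting material
2 | 3,4,6-tribromo-5-methylbenzene-1,2-diol | Cc1c(Br)c(O)c(O)c(Br)c1Br | intermediate
3 | 3,4,6-tribromo-5-methylcyclohexa-3,5-diene-1,2-dione | CC1=C(Br)C(=O)C(=O)C(Br)=C1Br | intermediate
4 | 2,3,5-tribromo-6-hydroxy-4-methylidenecyclohexa-2,5-dien-1-one | C=C1C(Br)=C(O)C(=O)C(Br)=C1Br | intermediate
5 | 3,4,6-tribromo-5-(hydroxymethyl)benzene-1,2-diol | OCc1c(Br)c(O)c(O)c(Br)c1Br | intermediate
6 | 3,4,6-tribromo-5-(hydroxymethyl)cyclohexa-3,5-diene-1,2-dione | OCC1=C(Br)C(=O)C(=O)C(Br)=C1Br | intermediate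
7 | 2,3,6-tribromo-4,5-dihydroxybenzaldehyde | O=Cc1c(Br)c(O)c(O)c(Br)c1Br | target

Total step count: 2. Longest linear sequence: 2.

## Points most likely to fail
The route has only two steps, so the two C–O-forming stages of step 2 are ranked separately.

1. Step 2, first oxygenation stage (2 → 5), the proposed new method.
   - Risk: o-quinone 3 may tautomerise too slowly. Water or acetate could then displace a vinylic bromine, or 4 could be trapped by 2 or 5 as benzyl aryl or dibenzyl ethers.
   - Fallback (known chemistry, no quinone involved): it sets out from 2 and comes back at 7. Acetylation with Ac2O/pyridine gives 3,4,6-tribromo-5-methyl-1,2-phenylene diacetate F1.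
   - Wohl–Ziegler double bromination (NBS 2.5 equiv, AIBN, PhCF3, reflux), as practised on 2,6-dihalotoluenes, gives 3,4,6-tribromo-5-(dibromomethyl)-1,2-phenylene diacetate F2.
   - Hot aqueous H2SO4/AcOH then hydrolyses both acetates and the gem-dibromide in one operation to give 7.

2. Step 2, second oxygenation stage (5 → 7).
   - Risk: the reaction may stall at alcohol 5 or its symmetrical ether, or the last DDQ equivalent may be lost to hydrolysis.
   - Fallback: it sets out from 5 and comes back at 7. Step 2 is run with 1.0 equiv DDQ at rt and 5 is isolated.
   - 48 % HBr in AcOH converts 5 into 3,4,6-tribromo-5-(bromomethyl)benzene-1,2-diol F3.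
   - A Kornblum oxidation (DMSO, NaHCO3, Ar, 80 °C) delivers the aldehyde oxygen from DMSO instead of by a quinone dehydrogenation and gives 7.

3. Step 1.
   - Risk: bromine may oxidise the free catechol to quinone-derived tars, or benzylic bromination may begin before the third ring position is filled.
   - Fallback: it sets out from 1 and comes back at 2. O-methylation (Me2SO4, K2CO3, acetone) gives 1,2-dimethoxy-4-methylbenzene F4, which cannot form a quinone.
   - Br2 (excess) with Fe powder in CH2Cl2 gives 1,2,4-tribromo-5,6-dimethoxy-3-methylbenzene F5.
   - BBr3 (CH2Cl2, −78 °C → rt) cleaves both ethers to give 2.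

## Further compounds
F1 | step 2 | 3,4,6-tribromo-5-methyl-1,2-phenylene diacetate | Cc1c(Br)c(OC(C)=O)c(OC(C)=O)c(Br)c1Br
F2 | step 2 | 3,4,6-tribromo-5-(dibromomethyl)-1,2-phenylene diacetate | BrC(Br)c1c(Br)c(OC(C)=O)c(OC(C)=O)c(Br)c1Br
F3 | step 2 | 3,4,6-tribromo-5-(bromomethyl)benzene-1,2-diol | BrCc1c(Br)c(O)c(O)c(Br)c1Br
F4 | step 1 | 1,2-dimethoxy-4-methylbenzene | Cc1ccc(OC)c(OC)c1
F5 | step 1 | 1,2,4-tribromo-5,6-dimethoxy-3-methylbenzene | Cc1c(Br)c(OC)c(OC)c(Br)c1Br
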